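**Retrosynthetic overview**

1. After all cuts, three bought compounds remain: racemic bromo acid 1, amino aldehyde 2 and quinolone 3 (ring B, complete from the start).
2. N1–C2 amide bond of ring A: acylation of 2 by 1 through acid chloride 4 gives anilide 5.
3. Key cut, C4–C3 of ring A: a carbene catalyst turns the aldehyde carbon of 5 into an acyl anion (Breslow intermediate), which displaces bromide at the amide alpha-carbon and closes ring A as 6.
4. CH2–C3 bond to ring B: 6 loses methanol to the exocyclic enone 7, which takes up 3 in a Michael addition to give the target 8.
5. Ring order: ring B is bought, ring A is closed last; both C–C bonds form in one flask.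

Assumption: the target is achiral (no stereocentre), so no enantiocontrol is needed; the one stereocentre of racemic 1, 4 and 5 is erased when ring A enolises in step 2.

**Route**

Step 1
Reactants: 1 2-bromo-3-methoxypropanoic acid (racemic); 2 2-(methylamino)benzaldehyde
Product: 5 racemic 2-bromo-N-(2-formylphenyl)-3-methoxy-N-methylpropanamide, via acid chloride 4 (not isolated)
Conditions: (COCl)2, cat. DMF, CH2Cl2, 0 °C to rt, evaporate; then 2, pyridine, CH2Cl2, 0 °C to rt
Reagents that add atoms: none
Why: N-acylation of a secondary aniline by an acid chloride (Schotten–Baumann-type amide formation), the same reaction type by which 2-(methylamino)aryl ketones are acylated with alpha-halo acyl halides; the aldehyde and the C–Br bond are untouched and the racemic stereocentre is of no consequence.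

Step 2
Reactants: 5 racemic 2-bromo-N-(2-formylphenyl)-3-methoxy-N-methylpropanamide; 3 4-hydroxy-1-methylquinolin-2(1H)-one
Product: 8 zanthobisquinolone [3,3'-methylenebis(4-hydroxy-1-methylquinolin-2(1H)-one)], via methoxymethylquinolone 6 (not isolated), via methylidenedione 7 (not isolated)
Conditions: 3-benzyl-5-(2-hydroxyethyl)-4-methylthiazolium chloride (20 mol%), i-Pr2NEt (2.5 equiv), 1,4-dioxane, 60 °C; then 3 (1.05 equiv), AcOH, 100 °C
Reagents that add atoms: none
Why: Proposed new method: the thiazol-2-ylidene adds to the aldehyde of 5 to give a Breslow intermediate (acyl anion equivalent) whose nucleophilic carbon displaces the bromide on the neighbouring amide alpha-carbon in a 6-exo-tet closure (or, equally productive, transfers one electron to the C–Br bond and recombines as a radical pair), so two natively electrophilic carbons are joined and ring A is closed as 6, the stereocentre vanishing on enolisation; acid then expels methanol from 6 to give enone 7, which C3 of 3 captures at once in a Michael addition (the second half of the classical methylene-bisquinolone condensation); the closest known reaction types are the carbene-catalysed intramolecular nucleophilic substitution of aldehydes carrying alkyl tosylates or halides to give chroman-4-ones and the carbene-catalysed radical acylation of alpha-bromo carbonyl compounds.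

**Compound list**

1 | 2-bromo-3-methoxypropanoic acid (racemic) | COCC(Br)C(=O)O | starting material
2 | 2-(methylamino)benzaldehyde | CNc1ccccc1C=O | starting material
3 | 4-hydroxy-1-methylquinolin-2(1H)-one | Cn1c(=O)cc(O)c2ccccc21 | starting material
4 | 2-bromo-3-methoxypropanoyl chloride (racemic) | COCC(Br)C(Cl)=O | intermediate
5 | 2-bromo-N-(2-formylphenyl)-3-methoxy-N-methylpropanamide (racemic) | COCC(Br)C(=O)N(C)c1ccccc1C=O | intermediate
6 | 4-hydroxy-3-(methoxymethyl)-1-methylquinolin-2(1H)-one | COCc1c(O)c2ccccc2n(C)c1=O | intermediate
7 | 1-methyl-3-methylidenequinoline-2,4(1H,3H)-dione | C=C1C(=O)c2ccccc2N(C)C1=O | intermediate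
8 | zanthobisquinolone, 3,3'-methylenebis(4-hydroxy-1-methylquinolin-2(1H)-one), achiral | Cn1c(=O)c(Cc2c(O)c3ccccc3n(C)c2=O)c(O)c2ccccc21 | target

**Totals and risks**

Total step count: 2. Longest linear sequence: 2 (1 + 2 → 5 → 8).

The route has only two steps, so both are ranked; step 2 gets two entries, one for each of its bond-forming stages.

Most likely to fail, first: step 2, ring-closing stage (5 → 6). The Breslow carbon must substitute at a secondary, branched carbon, and the free carbene can be alkylated by the bromide or the amine can eliminate HBr. The fallback sets out from 2 and comes back to the route at 7. Compound 2 is acylated with (E)-3-(phenylsulfonyl)prop-2-enoyl chloride F1, made in the flask from the known (E)-3-(phenylsulfonyl)prop-2-enoic acid and oxalyl chloride, to give (E)-N-(2-formylphenyl)-N-methyl-3-(phenylsulfonyl)prop-2-enamide F2. The same thiazolium chloride and i-Pr2NEt then close ring A by an intramolecular Stetter reaction, 6-exo-trig onto the alkene carbon beta to the sulfone, giving 4-hydroxy-1-methyl-3-[(phenylsulfonyl)methyl]quinolin-2(1H)-one F3. Its enolate expels benzenesulfinate to give 7, which 3 captures as in the main route. This replaces a substitution at sp3 carbon by a conjugate addition, which is the best-precedented reaction of acyl anion catalysis.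

Second: step 2, coupling stage (6 → 7 → 8). Methanol may leave sluggishly, or 7 may oligomerise before 3 adds. The fallback sets out from 6, isolated after the first stage by acidic work-up, and comes back at 8. Compound 6 is treated with HBr in AcOH at rt to give 3-(bromomethyl)-4-hydroxy-1-methylquinolin-2(1H)-one F4, a discrete alkylating agent. F4 is added at 0 °C to 3 and NaHCO3 in DMF, where C3 of 3 is alkylated to give 8.

Third: step 1. The amine of 2 is weakly nucleophilic (hydrogen-bonded to the aldehyde), and the alpha-bromo acid chloride can lose HBr or form a ketene with pyridine. The fallback sets out from 2 and comes back at 5. Compound 2 is acylated with acryloyl chloride and pyridine to give N-(2-formylphenyl)-N-methylprop-2-enamide F5. N-bromosuccinimide in methanol then adds Br and OMe across the alkene, bromine at the alpha-carbon and methoxide at the terminal carbon, to give 5; an aqueous acid wash returns any aldehyde acetal to the aldehyde.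

**Further compounds**

F1 | step 2 | (E)-3-(phenylsulfonyl)prop-2-enoyl chloride | O=C(Cl)/C=C/S(=O)(=O)c1ccccc1
F2 | step 2 | (E)-N-(2-formylphenyl)-N-methyl-3-(phenylsulfonyl)prop-2-enamide | CN(C(=O)/C=C/S(=O)(=O)c1ccccc1)c1ccccc1C=O
F3 | step 2 | 4-hydroxy-1-methyl-3-[(phenylsulfonyl)methyl]quinolin-2(1H)-one | Cn1c(=O)c(CS(=O)(=O)c2ccccc2)c(O)c2ccccc21
F4 | step 2 | 3-(bromomethyl)-4-hydroxy-1-methylquinolin-2(1H)-one | Cn1c(=O)c(CBr)c(O)c2ccccc21
F5 | step 1 | N-(2-formylphenyl)-N-methylprop-2-enamide | C=CC(=O)N(C)c1ccccc1C=O
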